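**Plan**
1. Retrosynthesis (chroman-2-one locants; unprimed = 5,7-dioxygenated half, primed = 5,6,7,8-tetraoxygenated half): the eight O-benzyl groups come off last; C3–C4 and C3'–C4' (lactone α-carbon to diaryl-methine carbon) are cut together; then the two aryl ester C–O bonds, leaving succinic anhydride and two o-hydroxybenzhydryl methyl ethers; each ether goes back to a salicylaldehyde and 4-benzyloxyphenylmagnesium bromide.
2. Enabling feature: C4 and C4' each bear a p-oxygenated phenyl ring and an o,p-oxygenated benzo ring, so each is a latent quinone-methide-type diarylmethyl cation six atoms from the α-carbon of the ester on its ortho oxygen; C2–C3–C3'–C2' is a succinate, so one bis(silyl ketene acetal) carries both nucleophilic carbons.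
3. Forward: phenols 5 and 13 are joined through succinic anhydride to the open-chain diester 16; 16 is converted into the (1Z,3Z)-bis(silyl ketene acetal) 17; one chiral-anion-catalysed cascade closes first one pyranone ring and then the other (17 → 19); hydrogenolysis gives the target.
4. Stereochemistry: C4 and C4' (both R) are set by the chiral counteranion in the two ring closures; C3 and C3' (both S, each cis to its C4 aryl group) follow from the Z geometry of the ketene acetals; the methoxy-bearing centres of 5, 13, 16 and 17 are racemic and are erased by ionisation; nothing basic follows the cascade.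

Key step: step 10

Assumption: the sense of induction of a confined chiral anion towards a diarylmethyl cation cannot be derived a priori; the IDPi enantiomer used is the one that gives the (4R,4'R) series, to be confirmed on a model half-ester.

**Step 1**
Reactants: 1 3,5-bis(benzyloxy)phenol
Product: 2 4,6-bis(benzyloxy)-2-hydroxybenzaldehyde
Conditions: MgCl2, Et3N, (CH2O)n, MeCN, reflux; aq. HCl work-up
Reagents that add atoms: paraformaldehyde (as formaldehyde) C=O
Why: Magnesium-mediated ortho-formylation (Casnati–Skattebøl): the magnesium phenoxide delivers formaldehyde only ortho to the free OH (both ortho sites are equivalent) and the hydroxymethyl intermediate is oxidised in situ by a second formaldehyde.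

**Step 2**
Reactants: 2 4,6-bis(benzyloxy)-2-hydroxybenzaldehyde; 3 4-(benzyloxy)phenylmagnesium bromide
Product: 5 rac-3,5-bis(benzyloxy)-2-[(4-benzyloxyphenyl)(methoxy)methyl]phenol, via benzhydrol diol 4 (not isolated)
Conditions: 3 (2.5 equiv), THF, 0 °C → rt; aq. NH4Cl; crude 4, MeOH, PPTS (cat.), 0 °C → rt
Reagents that add atoms: methanol CO
Why: Grignard addition to the salicylaldehyde (the first equivalent forms the phenoxide) followed by SN1 etherification, in which the electron-rich o-hydroxybenzhydrol ionises under mild acid via its o-quinone methide/benzhydryl cation and is trapped by solvent methanol; the new centre is racemic and is erased in step 10.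

**Step 3**
Reactants: 6 benzene-1,2,3,4-tetrol
Product: 7 1,2,3,4-tetrakis(benzyloxy)benzene
Conditions: BnBr (4.5 equiv), K2CO3, DMF, rt → 50 °C, argon
Reagents that add atoms: benzyl bromide BrCc1ccccc1
Why: Williamson etherification of all four phenolic OH groups, run air-free because the tetrol is oxidation-sensitive under base.

**Step 4**
Reactants: 7 1,2,3,4-tetrakis(benzyloxy)benzene
Product: 8 2,3,4,5-tetrakis(benzyloxy)benzaldehyde
Conditions: POCl3, DMF, 70 °C; ice-water
Reagents that add atoms: N,N-dimethylformamide CN(C)C=O; water O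
Why: Vilsmeier–Haack formylation of the electron-rich arene; the two free ring positions are equivalent, so a single aldehyde should result.

**Step 5**
Reactants: 8 2,3,4,5-tetrakis(benzyloxy)benzaldehyde
Product: 10 2,3,4,5-tetrakis(benzyloxy)phenol, via aryl formate 9 (not isolated)
Conditions: mCPBA, CH2Cl2, 0 °C → rt; then K2CO3 (cat.), MeOH, rt
Reagents that add atoms: 3-chloroperbenzoic acid OOC(=O)c1cccc(Cl)c1
Why: Dakin-type Baeyer–Villiger oxidation in which the electron-rich aryl group migrates to give the aryl formate, which is then methanolysed to the phenol.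

**Step 6**
Reactants: 10 2,3,4,5-tetrakis(benzyloxy)phenol
Product: 11 3,4,5,6-tetrakis(benzyloxy)-2-hydroxybenzaldehyde
Conditions: MgCl2, Et3N, (CH2O)n, MeCN, reflux; aq. HCl work-up
Reagents that add atoms: paraformaldehyde (as formaldehyde) C=O
Why: Magnesium-mediated ortho-formylation as in step 1; the only free ring position is the one ortho to the OH, so regiochemistry is fixed.

**Step 7**
Reactants: 11 3,4,5,6-tetrakis(benzyloxy)-2-hydroxybenzaldehyde; 3 4-(benzyloxy)phenylmagnesium bromide
Product: 13 rac-2,3,4,5-tetrakis(benzyloxy)-6-[(4-benzyloxyphenyl)(methoxy)methyl]phenol, via benzhydrol diol 12 (not isolated)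
Conditions: 3 (2.5 equiv), THF, 0 °C → rt; aq. NH4Cl; crude 12, MeOH, PPTS (cat.), 0 °C → rt
Reagents that add atoms: methanol CO
Why: Grignard addition and SN1 methanolysis of the o-hydroxybenzhydrol exactly as in step 2; the racemic methoxy-bearing centre is erased in step 10.

**Step 8**
Reactants: 13 rac-2,3,4,5-tetrakis(benzyloxy)-6-[(4-benzyloxyphenyl)(methoxy)methyl]phenol; 14 succinic anhydride; 5 rac-3,5-bis(benzyloxy)-2-[(4-benzyloxyphenyl)(methoxy)methyl]phenol
Product: 16 mixed diaryl succinate (diastereomer mixture at the two methoxy-bearing carbons), via hemisuccinate 15 (not isolated)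
Conditions: 14, Et3N, DMAP (cat.), CH2Cl2, rt; then 5, DIC, 0 °C → rt
Reagents that add atoms: none
Why: DMAP-catalysed opening of the cyclic anhydride by the hindered phenol gives only the mono-ester, which is coupled in the same flask with the second phenol by carbodiimide activation (Steglich esterification); this gives the unsymmetrical diester without statistical mixtures, and the basic medium preserves the acid-labile benzhydryl ethers.

**Step 9**
Reactants: 16 mixed diaryl succinate
Product: 17 (1Z,3Z)-bis(trimethylsilyl ketene acetal) of 16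
Conditions: LDA (2.3 equiv), TMSCl (5 equiv, in situ), THF/DMPU 4:1, −78 °C → 0 °C; evaporation, pentane, filtration under argon; used crude
Reagents that add atoms: chlorotrimethylsilane C[Si](C)(C)Cl
Why: Kinetic double enolisation of the succinate with in situ O-silylation, the chlorosilane trapping each aryl ester enolate before it can expel aryloxide; the polar cosolvent should give the Z(O) enolate geometry, with the chain carbon cis to OSiMe3 at both double bonds.

**Step 10**
Reactants: 17 (1Z,3Z)-bis(trimethylsilyl ketene acetal)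
Product: 19 (3S,3'S,4R,4'R)-5,5',6',7,7',8'-hexakis(benzyloxy)-4,4'-bis(4-benzyloxyphenyl)-[3,3'-bichromane]-2,2'-dione, via monolactone ketene acetal 18 (not isolated)
Conditions: IDPi (chiral imidodiphosphorimidate acid, 5 mol%, enantiomer giving the 4R,4'R configuration), toluene (0.01 M), −78 → −40 °C; then Et3N
Reagents that add atoms: none
Why: Proposed new method: the IDPi acid is silylated in situ by the ketene acetal and then abstracts methoxide as MeOSiMe3 from each benzhydryl ether, giving a doubly donor-stabilised (O-benzyl p-quinone-methide-type) diarylmethyl cation paired with the confined chiral anion, and the tethered ketene acetal carbon C3 attacks C4 and returns its silyl group to the anion; the closest known reaction types are the chiral-counteranion-directed Mukaiyama-type SN1 alkylation of secondary benzylic cations by silyl ketene acetals and the TMSOTf-promoted alkylation of ketene acetals by benzhydryl ethers, here made intramolecular and run twice in one flask. Each pyranone ring closes in a 6-(enolendo)-exo-trig mode (ketene acetal C=C inside the forming ring, the cation's aryl π-system outside), drawn as the 5,7-dioxygenated ring first (18) and the 5,6,7,8-tetraoxygenated ring second, either order converging on 19, while attack of C3 on the other cation would be a disfavoured seven-membered closure. C4 and C4' are set by the chiral anion, which should bind one rotamer of the cation, distinguishing the twisted 2,6-disubstituted oxygenated ring from the flat p-benzyloxyphenyl ring, and so expose one face to the tethered nucleophile; since both halves of the target have the same (3S,4R) sense, one catalyst preference serves both closures and the minor enantiomer of the first closure is diverted into a separable diastereomer. C3 and C3' are set by the Z geometry of the ketene acetals: the substituent trans to the ring oxygen becomes pseudo-equatorial while the p-benzyloxyphenyl group is forced pseudo-axial by A(1,3) strain with the peri C5 benzyloxy group, which gives the 3,4-cis relationship in each ring. The step needs C- over O-alkylation and intra- over intermolecular capture, secured by the carbon terminus of the ketene acetal, the six-atom tether through the ester oxygen and high dilution, and the non-basic medium should keep the epimerisable C3–H and C3'–H centres as formed.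

**Step 11**
Reactants: 19 octabenzyl bis-lactone
Product: 20 (3S,3'S,4R,4'R)-5,5',6',7,7',8'-hexahydroxy-4,4'-bis(4-hydroxyphenyl)-[3,3'-bichromane]-2,2'-dione
Conditions: H2 (1 atm), Pd/C, EtOAc/THF, trace AcOH, rt; filtration and concentration under argon
Reagents that add atoms: none
Why: Hydrogenolysis of aryl benzyl ethers over palladium under neutral, non-nucleophilic conditions should leave the lactones, the diarylmethine C–H bonds and the epimerisable α-centres untouched.

**Compound list**
1 | 3,5-bis(benzyloxy)phenol | Oc1cc(OCc2ccccc2)cc(OCc2ccccc2)c1 | starting material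
2 | 4,6-bis(benzyloxy)-2-hydroxybenzaldehyde | O=Cc1c(O)cc(OCc2ccccc2)cc1OCc1ccccc1 | intermediate
3 | 4-(benzyloxy)phenylmagnesium bromide | Br[Mg]c1ccc(OCc2ccccc2)cc1 | starting material
4 | rac-3,5-bis(benzyloxy)-2-[(4-benzyloxyphenyl)(hydroxy)methyl]phenol | OC(c1ccc(OCc2ccccc2)cc1)c1c(O)cc(OCc2ccccc2)cc1OCc1ccccc1 | intermediate
5 | rac-3,5-bis(benzyloxy)-2-[(4-benzyloxyphenyl)(methoxy)methyl]phenol | COC(c1ccc(OCc2ccccc2)cc1)c1c(O)cc(OCc2ccccc2)cc1OCc1ccccc1 | intermediate
6 | benzene-1,2,3,4-tetrol | Oc1ccc(O)c(O)c1O | starting material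
7 | 1,2,3,4-tetrakis(benzyloxy)benzene | C(Oc1ccc(OCc2ccccc2)c(OCc2ccccc2)c1OCc1ccccc1)c1ccccc1 | intermediate
8 | 2,3,4,5-tetrakis(benzyloxy)benzaldehyde | O=Cc1cc(OCc2ccccc2)c(OCc2ccccc2)c(OCc2ccccc2)c1OCc1ccccc1 | intermediate
9 | 2,3,4,5-tetrakis(benzyloxy)phenyl formate | O=COc1cc(OCc2ccccc2)c(OCc2ccccc2)c(OCc2ccccc2)c1OCc1ccccc1 | intermediate
10 | 2,3,4,5-tetrakis(benzyloxy)phenol | Oc1cc(OCc2ccccc2)c(OCc2ccccc2)c(OCc2ccccc2)c1OCc1ccccc1 | intermediate
11 | 3,4,5,6-tetrakis(benzyloxy)-2-hydroxybenzaldehyde | O=Cc1c(O)c(OCc2ccccc2)c(OCc2ccccc2)c(OCc2ccccc2)c1OCc1ccccc1 | intermediate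
12 | rac-2,3,4,5-tetrakis(benzyloxy)-6-[(4-benzyloxyphenyl)(hydroxy)methyl]phenol | OC(c1ccc(OCc2ccccc2)cc1)c1c(O)c(OCc2ccccc2)c(OCc2ccccc2)c(OCc2ccccc2)c1OCc1ccccc1 | intermediate
13 | rac-2,3,4,5-tetrakis(benzyloxy)-6-[(4-benzyloxyphenyl)(methoxy)methyl]phenol | COC(c1ccc(OCc2ccccc2)cc1)c1c(O)c(OCc2ccccc2)c(OCc2ccccc2)c(OCc2ccccc2)c1OCc1ccccc1 | intermediate
14 | succinic anhydride | O=C1CCC(=O)O1 | starting material
15 | 4-oxo-4-{2,3,4,5-tetrakis(benzyloxy)-6-[(4-benzyloxyphenyl)(methoxy)methyl]phenoxy}butanoic acid | COC(c1ccc(OCc2ccccc2)cc1)c1c(OC(=O)CCC(=O)O)c(OCc2ccccc2)c(OCc2ccccc2)c(OCc2ccccc2)c1OCc1ccccc1 | intermediate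
16 | 1-{3,5-bis(benzyloxy)-2-[(4-benzyloxyphenyl)(methoxy)methyl]phenyl} 4-{2,3,4,5-tetrakis(benzyloxy)-6-[(4-benzyloxyphenyl)(methoxy)methyl]phenyl} succinate | COC(c1ccc(OCc2ccccc2)cc1)c1c(OC(=O)CCC(=O)Oc2cc(OCc3ccccc3)cc(OCc3ccccc3)c2C(OC)c2ccc(OCc3ccccc3)cc2)c(OCc2ccccc2)c(OCc2ccccc2)c(OCc2ccccc2)c1OCc1ccccc1 | intermediate
17 | (1Z,3Z)-1-{3,5-bis(benzyloxy)-2-[(4-benzyloxyphenyl)(methoxy)methyl]phenoxy}-4-{2,3,4,5-tetrakis(benzyloxy)-6-[(4-benzyloxyphenyl)(methoxy)methyl]phenoxy}-1,4-bis(trimethylsilyloxy)buta-1,3-diene | C[Si](C)(C)O/C(Oc1cc(OCc2ccccc2)cc(OCc2ccccc2)c1C(OC)c1ccc(OCc2ccccc2)cc1)=C\C=C(/O[Si](C)(C)C)Oc1c(OCc2ccccc2)c(OCc2ccccc2)c(OCc2ccccc2)c(OCc2ccccc2)c1C(OC)c1ccc(OCc2ccccc2)cc1 | intermediate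
18 | (3S,4R)-5,7-bis(benzyloxy)-4-(4-benzyloxyphenyl)-3-[(Z)-2-aryloxy-2-(trimethylsilyloxy)vinyl]chroman-2-one (aryl = 2,3,4,5-tetrakis(benzyloxy)-6-[(4-benzyloxyphenyl)(methoxy)methyl]phenyl) | O=C1Oc2cc(OCc3ccccc3)cc(OCc3ccccc3)c2[C@@H](c2ccc(OCc3ccccc3)cc2)[C@H]1\C=C(/O[Si](C)(C)C)Oc1c(OCc2ccccc2)c(OCc2ccccc2)c(OCc2ccccc2)c(OCc2ccccc2)c1C(OC)c1ccc(OCc2ccccc2)cc1 | intermediate
19 | (3S,3'S,4R,4'R)-5,5',6',7,7',8'-hexakis(benzyloxy)-4,4'-bis(4-benzyloxyphenyl)-[3,3'-bichromane]-2,2'-dione | O=C1Oc2cc(OCc3ccccc3)cc(OCc3ccccc3)c2[C@@H](c2ccc(OCc3ccccc3)cc2)[C@H]1[C@H]1C(=O)Oc2c(OCc3ccccc3)c(OCc3ccccc3)c(OCc3ccccc3)c(OCc3ccccc3)c2[C@H]1c1ccc(OCc2ccccc2)cc1 | intermediate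
20 | (3S,3'S,4R,4'R)-5,5',6',7,7',8'-hexahydroxy-4,4'-bis(4-hydroxyphenyl)-[3,3'-bichromane]-2,2'-dione | O=C1Oc2cc(O)cc(O)c2[C@@H](c2ccc(O)cc2)[C@H]1[C@H]1C(=O)Oc2c(O)c(O)c(O)c(O)c2[C@H]1c1ccc(O)cc1 | target

**Step count and risks**
Total steps: 11. Longest linear sequence: 9 steps (6 → 20, steps 3–11).

Steps most likely to fail:

1. Step 10 (Proposed new method). The chiral anion may discriminate the faces of the diarylmethyl cation poorly, so that enantio- or diastereocontrol is low, or the catalyst may be inhibited by the many Lewis-basic benzyl ethers. Fallback (known chemistry, resolution in place of catalyst control): setting out from 17, the double closure is run with achiral TMSOTf (10 mol%, CH2Cl2, −78 °C), a standard Mukaiyama-type SN1 alkylation of silyl ketene acetals by benzhydryl ethers. It passes through racemic monolactone, that is 18 together with its enantiomer, the (3R,4S)-monolactone ketene acetal F1. The cis,cis bis-lactone is then obtained as the racemate, that is 19 together with its enantiomer, the (3R,3'R,4S,4'S)-octabenzyl bis-lactone F2. Other diastereomers are removed on silica, 19 is separated from F2 by preparative chromatography on a chiral stationary phase, and the route is rejoined at 19.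

2. Step 9. Geometric control may be lost in the double enolisation (or aryloxide may be partly eliminated from the ester enolate), which the cascade would translate into 3,4-trans lactones. Fallback (the C3/C3' configuration is taken from a kinetic protonation instead of from ketene acetal geometry): setting out from 16, enolisation and silylation without cosolvent (LDA, TMSCl, THF, −78 °C), the conditions that favour the E(O) enolate, should give the (1E,3E)-bis(silyl ketene acetal) F3. Cyclisation under the conditions of step 10 then passes through the (3R,4R)-trans-monolactone (E)-ketene acetal F4 to the (3R,3'R,4R,4'R)-trans,trans-octabenzyl bis-lactone F5. F5 is deprotonated twice (LiHMDS, 2.2 equiv, THF, −78 °C) to the dilithium (4R,4'R)-bis-enolate F6. This is protonated at −78 °C with 2,6-di-tert-butylphenol from the face anti to the pseudo-axial C4 and C4' aryl groups, which should place each α-substituent cis to its aryl neighbour and return the material to 19.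

3. Step 11. Hydrogenolysis of the four contiguous, crowded benzyl ethers may stall, or the very electron-rich pentaoxygenated ring of the product may be oxidised on the catalyst during filtration. Fallback (Lewis-acid dealkylation in place of catalytic hydrogenolysis): setting out from 19, BCl3 with pentamethylbenzene as cation scavenger (CH2Cl2, −78 °C), a known non-reductive cleavage of aryl benzyl ethers that tolerates aryl lactones and needs no catalyst filtration, leads directly to 20.

**Further compounds**
F1 | step 10 | (3R,4S)-5,7-bis(benzyloxy)-4-(4-benzyloxyphenyl)-3-[(Z)-2-aryloxy-2-(trimethylsilyloxy)vinyl]chroman-2-one (enantiomer of 18 at C3 and C4) | O=C1Oc2cc(OCc3ccccc3)cc(OCc3ccccc3)c2[C@H](c2ccc(OCc3ccccc3)cc2)[C@@H]1\C=C(/O[Si](C)(C)C)Oc1c(OCc2ccccc2)c(OCc2ccccc2)c(OCc2ccccc2)c(OCc2ccccc2)c1C(OC)c1ccc(OCc2ccccc2)cc1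
F2 | step 10 | (3R,3'R,4S,4'S)-5,5',6',7,7',8'-hexakis(benzyloxy)-4,4'-bis(4-benzyloxyphenyl)-[3,3'-bichromane]-2,2'-dione (enantiomer of 19) | O=C1Oc2cc(OCc3ccccc3)cc(OCc3ccccc3)c2[C@H](c2ccc(OCc3ccccc3)cc2)[C@@H]1[C@@H]1C(=O)Oc2c(OCc3ccccc3)c(OCc3ccccc3)c(OCc3ccccc3)c(OCc3ccccc3)c2[C@@H]1c1ccc(OCc2ccccc2)cc1
F3 | step 9 | (1E,3E)-bis(trimethylsilyl ketene acetal) of 16 (geometric isomer of 17) | C[Si](C)(C)O/C(Oc1cc(OCc2ccccc2)cc(OCc2ccccc2)c1C(OC)c1ccc(OCc2ccccc2)cc1)=C/C=C(/O[Si](C)(C)C)Oc1c(OCc2ccccc2)c(OCc2ccccc2)c(OCc2ccccc2)c(OCc2ccccc2)c1C(OC)c1ccc(OCc2ccccc2)cc1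
F4 | step 9 | (3R,4R)-5,7-bis(benzyloxy)-4-(4-benzyloxyphenyl)-3-[(E)-2-aryloxy-2-(trimethylsilyloxy)vinyl]chroman-2-one | O=C1Oc2cc(OCc3ccccc3)cc(OCc3ccccc3)c2[C@@H](c2ccc(OCc3ccccc3)cc2)[C@@H]1/C=C(/O[Si](C)(C)C)Oc1c(OCc2ccccc2)c(OCc2ccccc2)c(OCc2ccccc2)c(OCc2ccccc2)c1C(OC)c1ccc(OCc2ccccc2)cc1
F5 | step 9 | (3R,3'R,4R,4'R)-5,5',6',7,7',8'-hexakis(benzyloxy)-4,4'-bis(4-benzyloxyphenyl)-[3,3'-bichromane]-2,2'-dione | O=C1Oc2cc(OCc3ccccc3)cc(OCc3ccccc3)c2[C@@H](c2ccc(OCc3ccccc3)cc2)[C@@H]1[C@@H]1C(=O)Oc2c(OCc3ccccc3)c(OCc3ccccc3)c(OCc3ccccc3)c(OCc3ccccc3)c2[C@H]1c1ccc(OCc2ccccc2)cc1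
F6 | step 9 | dilithium (4R,4'R)-bis-enolate of the octabenzyl bis-lactone | [Li]OC=1Oc2cc(OCc3ccccc3)cc(OCc3ccccc3)c2[C@@H](c2ccc(OCc3ccccc3)cc2)C=1C1=C(O[Li])Oc2c(OCc3ccccc3)c(OCc3ccccc3)c(OCc3ccccc3)c(OCc3ccccc3)c2[C@H]1c1ccc(OCc2ccccc2)cc1
F0 | step 11 | none | none
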